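**Retrosynthetic overview**

- The target 11 has no stereocentre. It is reached last by removing two 4-methoxybenzyl groups from the exocyclic pyrimidine nitrogen of indole 10.
- The pyrrole ring of 10 is opened at the C2–C3 bond: C2 is the carbon of an aryl isocyanide and C3 is a CH2 group, giving isocyanide 9.
- The strategy rests on the pyrimidin-4-yl group at indole C3. In 9 the future C3 is a CH2 bonded to the benzene ring and to pyrimidine C4, and its anion is shared with pyrimidine N1 and N3, so an alkoxide is enough to generate it.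
- 9 comes from nitro compound 6 by reduction, N-formylation and dehydration. The aryl–CH2 bond of 6 comes from SNAr of the lateral anion of methylpyrimidine 3 on fluoronitroarene 5, which also fixes the 5,6-dibromo pattern.
- 3 comes from 1 and 2, and 5 from 4 by nitration. The benzene and pyrimidine rings are bought; the pyrrole ring is the only ring formed, in step 7.

Key step: step 7

**Route**

Step 1
Reactants: 1 2-chloro-4-methylpyrimidine; 2 bis(4-methoxybenzyl)amine
Product: 3 N,N-bis(4-methoxybenzyl)-4-methylpyrimidin-2-amine
Conditions: K2CO3, DMSO, 110 °C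
Reagents that add atoms: none
Why: SNAr of the secondary amine at pyrimidine C2, which lies between both ring nitrogens and carries the chloride leaving group; the 4-methyl group does not interfere.

Step 2
Reactants: 4 1,2-dibromo-4-fluorobenzene
Product: 5 1,2-dibromo-4-fluoro-5-nitrobenzene
Conditions: fuming HNO3, conc. H2SO4, 0 °C → rt
Reagents that add atoms: nitric acid, O[N+](=O)[O-]
Why: electrophilic aromatic nitration should go to C5, which is ortho to fluorine and para to the C2 bromine, whereas C3 is crowded between F and Br and C6 is meta to fluorine; minor isomers should be removable by crystallisation.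

Step 3
Reactants: 3 N,N-bis(4-methoxybenzyl)-4-methylpyrimidin-2-amine; 5 1,2-dibromo-4-fluoro-5-nitrobenzene
Product: 6 4-[(4,5-dibromo-2-nitrophenyl)methyl]-N,N-bis(4-methoxybenzyl)pyrimidin-2-amine
Conditions: LiN(SiMe3)2 (2.2 equiv), THF, −78 → −20 °C; then 5 added slowly, −78 → 0 °C; aq NH4Cl
Reagents that add atoms: none
Why: lateral deprotonation of the 4-methyl group gives an aza-enolate-type anion that should displace fluoride ortho to the nitro group (SNAr), fluoride leaving far faster than the bromide para to the nitro group, while the second equivalent of base takes up the more acidic CH2 proton of the product.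

Step 4
Reactants: 6 4-[(4,5-dibromo-2-nitrophenyl)methyl]-N,N-bis(4-methoxybenzyl)pyrimidin-2-amine
Product: 7 4-[(2-amino-4,5-dibromophenyl)methyl]-N,N-bis(4-methoxybenzyl)pyrimidin-2-amine
Conditions: Fe powder, NH4Cl, EtOH–H2O, 75 °C
Reagents that add atoms: none
Why: Béchamp-type reduction of the nitro group by iron, which should leave the aryl bromides, the N-benzyl groups and the pyrimidine untouched, unlike catalytic hydrogenation.

Step 5
Reactants: 7 4-[(2-amino-4,5-dibromophenyl)methyl]-N,N-bis(4-methoxybenzyl)pyrimidin-2-amine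
Product: 8 N-[2-[[2-[bis(4-methoxybenzyl)amino]pyrimidin-4-yl]methyl]-4,5-dibromophenyl]formamide
Conditions: acetic formic anhydride (preformed from HCO2H and Ac2O, 55 °C), THF, 0 °C → rt
Reagents that add atoms: acetic formic anhydride, CC(=O)OC=O (prepared beforehand from formic acid, OC=O, and acetic anhydride, CC(=O)OC(C)=O)
Why: N-formylation by the mixed anhydride, which transfers its more electrophilic formyl group to the aniline nitrogen, the only N–H nucleophile present because the pyrimidine amine is fully substituted.

Step 6
Reactants: 8 N-[2-[[2-[bis(4-methoxybenzyl)amino]pyrimidin-4-yl]methyl]-4,5-dibromophenyl]formamide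
Product: 9 4-[(4,5-dibromo-2-isocyanophenyl)methyl]-N,N-bis(4-methoxybenzyl)pyrimidin-2-amine
Conditions: POCl3, Et3N, CH2Cl2, −20 → 0 °C; cold aqueous work-up
Reagents that add atoms: none
Why: Ugi-type dehydration of an N-aryl formamide (O-phosphorylation, then base-induced elimination) should give the isocyanide, and triethylamine is too weak to deprotonate the CH2, so 9 can be isolated.

Step 7
Reactants: 9 4-[(4,5-dibromo-2-isocyanophenyl)methyl]-N,N-bis(4-methoxybenzyl)pyrimidin-2-amine
Product: 10 4-(5,6-dibromo-1H-indol-3-yl)-N,N-bis(4-methoxybenzyl)pyrimidin-2-amine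
Conditions: KOtBu (1.5 equiv), THF, −20 °C → rt; aq NH4Cl
Reagents that add atoms: none
Why: KOtBu should remove a proton from the CH2 flanked by the benzene ring and pyrimidine C4, and the carbanion should add to the divalent carbon of the ortho isocyanide, which forms the C2–C3 bond and an imidoyl anion at C2; protonation at C2 by tert-butanol and removal of the acidic C3–H then give the aromatic indolide, which is protonated at N1 on quench. The closest known reaction is the Ito–Saegusa indole synthesis, the base-induced cyclisation of ortho-alkylphenyl isocyanides, including its variants in which the CH2 carries a second acceptor group. The pyrrole ring closes in a 5-endo-dig mode, since both atoms of the N≡C unit end up inside the new five-membered ring and the nucleophile attacks its terminal, carbene-like carbon. No stereocentre is formed. The step needs chemoselectivity: attack of the internal carbanion on the isocyanide carbon must outrun tert-butoxide addition to the isocyanide, isocyanide oligomerisation and any reaction at the two C–Br bonds; the acidity of the doubly activated CH2 allows a bulky alkoxide instead of an alkyllithium, so no bromine–metal exchange can occur, and the intramolecular five-membered closure is favoured at low temperature and moderate dilution.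

Step 8
Reactants: 10 4-(5,6-dibromo-1H-indol-3-yl)-N,N-bis(4-methoxybenzyl)pyrimidin-2-amine
Product: 11 Meridianin F, 4-(5,6-dibromo-1H-indol-3-yl)pyrimidin-2-amine
Conditions: TFA, anisole, 70 °C; then aq NaHCO3
Reagents that add atoms: none
Why: acidolytic N-debenzylation, in which both 4-methoxybenzyl groups should leave as stabilised cations that anisole traps by Friedel–Crafts alkylation, while the protonated 3-pyrimidinyl-5,6-dibromoindole is deactivated toward benzylation and the aryl bromides are inert.

**Compound list**

1 | 2-chloro-4-methylpyrimidine | Cc1ccnc(Cl)n1 | starting material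
2 | bis(4-methoxybenzyl)amine | COc1ccc(CNCc2ccc(OC)cc2)cc1 | starting material
3 | N,N-bis(4-methoxybenzyl)-4-methylpyrimidin-2-amine | COc1ccc(CN(Cc2ccc(OC)cc2)c2nccc(C)n2)cc1 | intermediate
4 | 1,2-dibromo-4-fluorobenzene | Fc1ccc(Br)c(Br)c1 | starting material
5 | 1,2-dibromo-4-fluoro-5-nitrobenzene | O=[N+]([O-])c1cc(Br)c(Br)cc1F | intermediate
6 | 4-[(4,5-dibromo-2-nitrophenyl)methyl]-N,N-bis(4-methoxybenzyl)pyrimidin-2-amine | COc1ccc(CN(Cc2ccc(OC)cc2)c2nccc(Cc3cc(Br)c(Br)cc3[N+](=O)[O-])n2)cc1 | intermediate
7 | 4-[(2-amino-4,5-dibromophenyl)methyl]-N,N-bis(4-methoxybenzyl)pyrimidin-2-amine | COc1ccc(CN(Cc2ccc(OC)cc2)c2nccc(Cc3cc(Br)c(Br)cc3N)n2)cc1 | intermediate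
8 | N-[2-[[2-[bis(4-methoxybenzyl)amino]pyrimidin-4-yl]methyl]-4,5-dibromophenyl]formamide | COc1ccc(CN(Cc2ccc(OC)cc2)c2nccc(Cc3cc(Br)c(Br)cc3NC=O)n2)cc1 | intermediate
9 | 4-[(4,5-dibromo-2-isocyanophenyl)methyl]-N,N-bis(4-methoxybenzyl)pyrimidin-2-amine | [C-]#[N+]c1cc(Br)c(Br)cc1Cc1ccnc(N(Cc2ccc(OC)cc2)Cc2ccc(OC)cc2)n1 | intermediate
10 | 4-(5,6-dibromo-1H-indol-3-yl)-N,N-bis(4-methoxybenzyl)pyrimidin-2-amine | COc1ccc(CN(Cc2ccc(OC)cc2)c2nccc(-c3c[nH]c4cc(Br)c(Br)cc34)n2)cc1 | intermediate
11 | Meridianin F, 4-(5,6-dibromo-1H-indol-3-yl)pyrimidin-2-amine | Nc1nccc(-c2c[nH]c3cc(Br)c(Br)cc23)n1 | target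

**Step count**

Total: 8 steps. Longest linear sequence: 7 steps (from 1 through steps 1, 3, 4, 5, 6, 7, 8, or from 4 through steps 2 to 8).

**Steps most likely to fail**

Step 7. The delocalised carbanion may add to the isocyanide carbon too slowly, so that tert-butoxide addition or oligomerisation consumes the isocyanide. A first adjustment within the step would be a catalytic amount of Cu2O (monovalent copper), which activates the isocyanide in the active-methylene variant of this cyclisation. The fallback closes the pyrrole ring at N1–C2 instead and sets out from 6. Heating 6 with N,N-dimethylformamide dimethyl acetal in DMF at 110 °C should condense the same acidic CH2 to the enamine 4-[1-(4,5-dibromo-2-nitrophenyl)-2-(dimethylamino)ethenyl]-N,N-bis(4-methoxybenzyl)pyrimidin-2-amine F1 (alkene geometry not controlled and of no consequence). Reduction of the nitro group with Fe powder in AcOH at 80 °C should then let the new aniline add to the enamine carbon and expel dimethylamine (Leimgruber–Batcho-type indole synthesis), coming back to the route at 10.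

Step 3. Electron transfer from the lateral anion to the nitroarene, substitution at the bromine-bearing carbon para to the nitro group, or a second arylation by the product anion could erode the coupling. The fallback tames the nucleophile as an ester enolate and sets out from 3. Lateral acylation with LiN(SiMe3)2 (2.2 equiv) and di-tert-butyl dicarbonate in THF at −78 °C should give tert-butyl 2-[2-[bis(4-methoxybenzyl)amino]pyrimidin-4-yl]acetate F2. Its enolate (K2CO3, DMF, rt) should displace the fluoride of 5 as a malonate-type nucleophile, giving racemic tert-butyl 2-[2-[bis(4-methoxybenzyl)amino]pyrimidin-4-yl]-2-(4,5-dibromo-2-nitrophenyl)acetate F3. Brief treatment with TFA in CH2Cl2 at 0 °C → rt should cleave the tert-butyl ester, and the resulting α-pyrimidinyl acid should lose CO2 spontaneously, coming back to the route at 6.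

Step 8. The 4-methoxybenzyl cations may be captured by the indole ring, or the second benzyl group may be lost incompletely. The fallback avoids benzyl protection altogether by carrying a methylthio group at pyrimidine C2 and introducing the nitrogen last. It sets out from 5.
- The fluoride of 5 is displaced by the lateral anion of purchased 4-methyl-2-(methylthio)pyrimidine F4 (LiN(SiMe3)2, THF, −78 °C) to give 4-[(4,5-dibromo-2-nitrophenyl)methyl]-2-(methylthio)pyrimidine F5.
- The chemistry of steps 4 to 7 is then repeated: Fe/NH4Cl to 4,5-dibromo-2-[[2-(methylthio)pyrimidin-4-yl]methyl]aniline F6; acetic formic anhydride to N-[4,5-dibromo-2-[[2-(methylthio)pyrimidin-4-yl]methyl]phenyl]formamide F7; POCl3/Et3N to 4-[(4,5-dibromo-2-isocyanophenyl)methyl]-2-(methylthio)pyrimidine F8; KOtBu to 5,6-dibromo-3-[2-(methylthio)pyrimidin-4-yl]-1H-indole F9.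
- mCPBA (CH2Cl2, 0 °C) should oxidise the sulfide to 5,6-dibromo-3-[2-(methylsulfonyl)pyrimidin-4-yl]-1H-indole F10.
- NH3 in dioxane (sealed tube, 100 °C) should displace methanesulfinate at C2 by SNAr, coming back to the route at 11.

**Further compounds**

F1 | step 7 | 4-[1-(4,5-dibromo-2-nitrophenyl)-2-(dimethylamino)ethenyl]-N,N-bis(4-methoxybenzyl)pyrimidin-2-amine | COc1ccc(CN(Cc2ccc(OC)cc2)c2nccc(C(=CN(C)C)c3cc(Br)c(Br)cc3[N+](=O)[O-])n2)cc1
F2 | step 3 | tert-butyl 2-[2-[bis(4-methoxybenzyl)amino]pyrimidin-4-yl]acetate | COc1ccc(CN(Cc2ccc(OC)cc2)c2nccc(CC(=O)OC(C)(C)C)n2)cc1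
F3 | step 3 | tert-butyl 2-[2-[bis(4-methoxybenzyl)amino]pyrimidin-4-yl]-2-(4,5-dibromo-2-nitrophenyl)acetate (racemic) | COc1ccc(CN(Cc2ccc(OC)cc2)c2nccc(C(C(=O)OC(C)(C)C)c3cc(Br)c(Br)cc3[N+](=O)[O-])n2)cc1
F4 | step 8 | 4-methyl-2-(methylthio)pyrimidine (purchased) | CSc1nccc(C)n1
F5 | step 8 | 4-[(4,5-dibromo-2-nitrophenyl)methyl]-2-(methylthio)pyrimidine | CSc1nccc(Cc2cc(Br)c(Br)cc2[N+](=O)[O-])n1
F6 | step 8 | 4,5-dibromo-2-[[2-(methylthio)pyrimidin-4-yl]methyl]aniline | CSc1nccc(Cc2cc(Br)c(Br)cc2N)n1
F7 | step 8 | N-[4,5-dibromo-2-[[2-(methylthio)pyrimidin-4-yl]methyl]phenyl]formamide | CSc1nccc(Cc2cc(Br)c(Br)cc2NC=O)n1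
F8 | step 8 | 4-[(4,5-dibromo-2-isocyanophenyl)methyl]-2-(methylthio)pyrimidine | CSc1nccc(Cc2cc(Br)c(Br)cc2[N+]#[C-])n1
F9 | step 8 | 5,6-dibromo-3-[2-(methylthio)pyrimidin-4-yl]-1H-indole | CSc1nccc(-c2c[nH]c3cc(Br)c(Br)cc23)n1
F10 | step 8 | 5,6-dibromo-3-[2-(methylsulfonyl)pyrimidin-4-yl]-1H-indole | CS(=O)(=O)c1nccc(-c2c[nH]c3cc(Br)c(Br)cc23)n1
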